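## Structural features

The target 20 is a single-ring 1,2-dioxolane (ring atoms O1, O2, C3, C4, C5). C3 carries a methyl group and a CH2CO2H arm, C5 carries a methyl group and an unbranched C15 chain, and C4 is a bare CH2. The stereocentres C3 and C5 are not adjacent but 1,3-related across C4, with arm and chain trans; neither bears hydrogen, so they cannot epimerise, but they also cannot be set by enolate, hydride or hydrogenation chemistry. The chain runs through six CH2 groups to a (7E,9E)-diene, one doubly allylic CH2 (C11) and a (12Z)-alkene, so three alkene geometries must be delivered as well. Fragile elements are the O–O bond (low-valent metals, phosphines, strong hydride donors, hydrogenation, radical reductants), the β-peroxy carboxyl arm (an α-carbanion can expel the peroxide oxygen from C3 and open the ring) and the skipped triene (autoxidation, isomerisation, electrophiles). The ring is otherwise robust, because the lack of hydrogen on C3 and C5 excludes Kornblum–DeLaMare fragmentation. The real difficulty is to make two oxygen-bearing quaternary carbons on a peroxide ring with defined relative and absolute configuration, and to finish without reducing conditions. The key step uses the fact that C5 (methyl, chain, bond to O1) is a disguised methyl ketone carbon and that C4–C3 (methyl, two-carbon arm) is a masked 3-methylbut-3-enyl unit; O1–O2–C5 can therefore arrive as a peroxycarbenium ion and C4–C3 as a 1,1-disubstituted alkene, closing the ring through C4–C5 and O2–C3.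

## Logic of the disconnections

20 to 18 (through 19): no skeletal bond is cut; the carboxyl carbon of the arm is taken back to the alcohol level. A carbonyl β to the peroxide cannot be carried through base-mediated chain building. The gain is an inert CH2CH2O arm for the whole sequence. The demand is a last oxidation that spares O–O and triene and never exposes 19 to base.

18 to 17: the O–Si bond. The hydroxyl stays masked by the silyl group already present in the ring-forming step, so no protecting-group exchange is needed. The forward step must cleave silicon without touching peroxide or triene.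

17 to 13 plus 16: the C9=C10 double bond of the chain. This cut separates the conjugated diene from the skipped Z-alkene, so C12=C13 arrives ready-made in 16 and C7=C8 in 13. The gain is a C6 reagent and a C9 enal. The demand is an E-selective olefination that uses no reductant and a base the ring tolerates.

16 to 15 to 14: the two S–O bonds, then the C–S bond. This leads to a commercial alcohol that already holds the Z-alkene. The forward steps must oxidise sulfur without epoxidising the alkene.

13 to 12: the C7=C8 double bond, a two-carbon formyl olefination. A stabilised ylide gives the E-enal in one operation. The demand is clean mono-homologation.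

12 to 11: no skeletal bond; aldehyde back to methyl ester. The ester is the form that survives the Lewis acid and the cations of ring formation. The demand is a partial reduction that stops at the aldehyde and leaves O–O alone.

11 to 10: no bond is cut; the single enantiomer is traced to the racemate, since the ring-forming step has no source of absolute control. The demand is a physical resolution placed early, so that no later step is spent on the wrong enantiomer.

10 to 7 plus 9: the C4–C5 and O2–C3 bonds. Both quaternary carbons are then made from planar cationic carbons, so crowding is no obstacle, and ring, two skeletal bonds and both stereocentres come from one step. The gain is two simple acyclic fragments. The demand is an alkene that directs the cation to C3, spectator groups that cannot intercept the cations, and separation of the trans isomer.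

7 to 6 to 4 to 3 to 1 (through 2): in turn the O–Si bond of the silyl peroxide, the C8–OO bond (peroxide oxygens from 5), the ketal C–O bonds and the C8–C9 bond of the methyl ketone. Each cut removes one functional group until a commercial half-ester remains. The demands are mono-exchange at the ketal carbon and a methyl transfer that stops at the ketone with the ester present.

9 to 8: the O–Si bond, leading to a commercial alkenol. The silyl ether must be bulky, stable to SnCl4 and unable to participate.

## Other disconnections considered

Alternative 1: The cut removes both exocyclic C–CH2 bonds (C3–CH2 and C5–CH2) from an already closed dioxolane. In the forward step TiCl4 would ionise the bis-peroxyketal 3,5-dimethoxy-3,5-dimethyl-1,2-dioxolane A1 at one ketal carbon and then the other, and 1-methoxy-1-(trimethylsilyloxy)ethene A2 would trap each cyclic peroxycarbenium ion to give the diester A3 as a racemate.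
- In favour: the O–O bond is in place from the first step and from very cheap materials. The acetic ester arm arrives at its final oxidation level; this is better than the chosen plan, which must oxidise an alcohol next to a triene at the end.
- Mechanism: the same family of Lewis-acid peroxycarbenium chemistry, so the two plans are equal on precedent.
- Against: A3 has two identical arms. The C15 chain must be grown from one CH2CO2Me group whose ester carbon has to end as a CH2. This needs statistical differentiation of two homotopic esters, reduction, a five-carbon extension and saturation of the new alkene without hydrogenolysis of O–O, before the triene end-game starts. All of it would be done with a β-peroxy ester on board, which risks ring opening under basic olefination conditions.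
- Stereochemistry: the second trapping has only the weak methyl-versus-arm bias, so isomer separation and resolution are still needed; equal to the chosen plan, not better.
- Step economy: worse, because the chosen plan brings in seven chain carbons together with the ring.

Alternative 2: The cut is O1–C5 alone. In the forward step N-iodosuccinimide would activate the trisubstituted alkene of hydroperoxide A4, and the hydroperoxy oxygen would attack the methyl-bearing carbon in 5-exo mode anti to iodine, giving the iodoalkyl dioxolane A5.
- In favour: C3 exists before ring closure and could be introduced enantioenriched, so no resolution would be needed; on absolute configuration this is better than the chosen plan. The closure is regiochemically secure (5-exo, Markovnikov), and on that point the two plans are equal.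
- Against: A4 is a multi-step objective in itself (a configured tertiary hydroperoxide plus an alkene of defined geometry), and a free hydroperoxide must be carried into an electrophilic step. C5 is controlled only by 1,3-induction from a centre whose methyl and hydroxyethyl groups differ little, so a cis/trans mixture is again likely; an equal weakness. The iodine must then be removed by a radical reduction in the presence of O–O, a liability the chosen plan does not have.
- Step economy: longer, because fragment synthesis and deiodination are added.

Alternative 3: The cut removes both C–O bonds of the peroxide (O2–C3 and O1–C5), with hydrogen peroxide 5 as linchpin. In the forward step Me3SiOTf would let 5 open one oxetane of the C2-symmetric bis-oxetane A6 at its tertiary carbon, and the new hydroperoxide would open the second oxetane 5-exo, giving the diol A7.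
- In favour: if both openings are invertive, relative and absolute configuration both follow from A6; on stereocontrol this is clearly better than the chosen plan. The hydroxyethyl arm is the same arm the chosen plan oxidises at the end, so the two are equal there.
- Against: A6 needs its own asymmetric synthesis of two tertiary ether centres. Opening at a tertiary carbon has carbocation character and may leak stereochemistry, and double intermolecular opening competes with ring closure. A7 has two identical arms, and one of them must be lengthened by thirteen carbons through an sp3–sp3 junction next to a peroxide.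
- Step economy: worse, because the chain carbons arrive late and one at a time in strategy terms, whereas the chosen plan installs a C8 ester chain with the ketone.

Key step: step 6

Remarks on the chemistry:
- Ring atoms are labelled O1, O2, C3 (arm carbon), C4, C5 (chain carbon). In the systematic names of 10 to 13 the locants 3 and 5 are exchanged because the heptanoate chain is the parent; both centres are S there, so nothing is ambiguous.
- The silyl ethers and alcohols are (3S,5S) and 19 and 20 are (3R,5S). This is the same spatial arrangement: the descriptor at the arm carbon changes only because CH2CHO and CH2CO2H outrank the ring CH2.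
- The fragment structures were checked against the target: the ester carbon of 7 becomes C7 of the chain, 13 adds C8 and C9, and 16 adds C10 to C15. No correction was needed, and the fragment pair is kept as it stands.
- Racemates are drawn as one enantiomer.
- Hydroperoxide solutions are assumed to be handled on modest scale behind a shield and never concentrated to dryness.

## Route

Step 1
Reactants: 1 monomethyl suberate
Product: 3 methyl 8-oxononanoate, via methyl 8-chloro-8-oxooctanoate 2 (not isolated)
Conditions: (COCl)2, DMF (cat.), CH2Cl2, 0 °C → rt; evaporate; then MeMgBr, Fe(acac)3 (3 mol%), THF, −78 °C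
Reagents that add atoms: oxalyl chloride, O=C(Cl)C(Cl)=O (chlorine of 2); methylmagnesium bromide, C[Mg]Br (methyl of 3)
Why: The acid is converted to its chloride by Vilsmeier-type activation, and iron-catalysed acylation of the Grignard reagent at −78 °C is much faster than addition to the ketone formed or to the methyl ester, so the reaction should stop at the methyl ketone.

Step 2
Reactants: 3 methyl 8-oxononanoate
Product: 4 methyl 8,8-dimethoxynonanoate
Conditions: HC(OMe)3, MeOH, TsOH·H2O (cat.), rt; Et3N quench
Reagents that add atoms: trimethyl orthoformate, COC(OC)OC; methanol, CO
Why: Acid-catalysed ketalisation driven by the orthoformate as water scavenger; the methyl ester is degenerate in methanol.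

Step 3
Reactants: 4 methyl 8,8-dimethoxynonanoate; 5 hydrogen peroxide
Product: 6 methyl 8-hydroperoxy-8-methoxynonanoate (racemic)
Conditions: 5 (anhydrous, in Et2O, 3 equiv), camphorsulfonic acid (cat.), Et2O, 0 °C; NaHCO3 quench
Reagents that add atoms: none
Why: Acid-catalysed perhydrolysis (transketalisation): the ketal ionises to an oxocarbenium ion that is captured by the α-effect nucleophile H2O2, and short contact at 0 °C should hold the exchange at the mono-peroxy stage. The new stereocentre at C8 is racemic and is erased when the ketal is ionised in step 6.

Step 4
Reactants: 6 methyl 8-hydroperoxy-8-methoxynonanoate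
Product: 7 methyl 8-methoxy-8-(triethylsilylperoxy)nonanoate (racemic)
Conditions: Et3SiCl, imidazole, DMAP (cat.), CH2Cl2, 0 °C
Reagents that add atoms: chlorotriethylsilane, CC[Si](Cl)(CC)CC
Why: Standard O-silylation of an acidic hydroperoxide; the triethylsilyl group is the one expected to leave cleanly from oxygen in the ring closure of step 6.

Step 5
Reactants: 8 3-methylbut-3-en-1-ol
Product: 9 tert-butyl(3-methylbut-3-enyloxy)diphenylsilane
Conditions: t-BuPh2SiCl, imidazole, CH2Cl2, rt
Reagents that add atoms: tert-butylchlorodiphenylsilane, CC(C)(C)[Si](Cl)(c1ccccc1)c1ccccc1
Why: Standard silylation of a primary alcohol; the group is stable to SnCl4 at low temperature, cannot participate, and supplies a chromophore for step 7.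

Step 6
Reactants: 7 methyl 8-methoxy-8-(triethylsilylperoxy)nonanoate; 9 tert-butyl(3-methylbut-3-enyloxy)diphenylsilane
Product: 10 methyl 7-[(3S*,5S*)-5-[2-(tert-butyldiphenylsilyloxy)ethyl]-3,5-dimethyl-1,2-dioxolan-3-yl]heptanoate (trans racemate)
Conditions: SnCl4 (1.1 equiv), 9 (2 equiv), CH2Cl2, −78 °C; aq. NaHCO3; SiO2 chromatography (trans isomer)
Reagents that add atoms: none
Why: SnCl4 removes methoxide from 7 and leaves a peroxycarbenium ion, a planar carbocation at the former ketone carbon (C5) stabilised by the adjacent silylperoxy oxygen O1. The CH2 terminus of 9 adds to this carbon and forms C4–C5, and because the alkene is 1,1-disubstituted the positive charge lands on the fully substituted carbon, C3. The distal, silicon-bearing peroxide oxygen O2 then captures this tertiary cation and forms O2–C3 while the triethylsilyl group leaves to methoxide, so the dioxolane closes by a five-membered cation–oxygen collapse in which both former alkene carbons become ring members (formally endo to the alkene, but unconstrained because the π bond is already spent in a stepwise process). The closest known reaction type is the SnCl4- or TiCl4-promoted (3+2) annulation of triethylsilylperoxy ketals with simple alkenes to 1,2-dioxolanes, for which 1,1-disubstituted alkenes are among the most suitable partners. C5 becomes stereogenic in the C–C bond formation on a planar cation in an achiral environment and is therefore racemic; C3 becomes stereogenic in the ring closure, where only the modest size difference between methyl and the longer group at each centre decides which face of the C3 cation O2 reaches. A mixture of cis and trans racemates is therefore expected, from which the trans racemate 10 is to be separated on silica and identified by NOE contacts and by the near-equivalence of the two C4 protons expected for its pseudo-C2-symmetric pattern. The selectivities the step needs are regiochemical (cation at C3) and chemoselective (no interception by ester or ether oxygen); the first is secured by the 1,1-disubstitution, the second by the remoteness of the ester and by the fact that the silyl ether oxygen could reach C3 only through a four-membered ring, which is why a bulky silyl ether is preferred to any acyl group. Low temperature and a non-nucleophilic solvent are chosen to disfavour proton loss from the C3 cation and Hock-type fragmentation of the peroxycarbenium ion.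

Step 7
Reactants: 10 methyl 7-[(3S*,5S*)-5-[2-(tert-butyldiphenylsilyloxy)ethyl]-3,5-dimethyl-1,2-dioxolan-3-yl]heptanoate (trans racemate)
Product: 11 methyl 7-[(3S,5S)-5-[2-(tert-butyldiphenylsilyloxy)ethyl]-3,5-dimethyl-1,2-dioxolan-3-yl]heptanoate
Conditions: preparative HPLC on amylose tris(3,5-dimethylphenylcarbamate)/SiO2, hexane/i-PrOH, rt
Reagents that add atoms: none
Why: Resolution on a chiral stationary phase: the enantiomers form transient diastereomeric adsorbates of different stability, and the diphenylsilyl group offers π-contacts and UV detection. No bond is made or broken, so both stereocentres are untouched; the absolute configuration of the collected fraction must be confirmed by X-ray analysis of a crystalline heavy-atom derivative or by correlation at the end.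

Step 8
Reactants: 11 methyl 7-[(3S,5S)-5-[2-(tert-butyldiphenylsilyloxy)ethyl]-3,5-dimethyl-1,2-dioxolan-3-yl]heptanoate
Product: 12 7-[(3S,5S)-5-[2-(tert-butyldiphenylsilyloxy)ethyl]-3,5-dimethyl-1,2-dioxolan-3-yl]heptanal
Conditions: i-Bu2AlH (1.1 equiv), CH2Cl2, −78 °C; MeOH, then aq. KNaC4H4O6
Reagents that add atoms: none
Why: Partial ester reduction: at −78 °C the aluminium hemiacetal formed by one hydride transfer persists until work-up, so the aldehyde is released only after the hydride is destroyed. The fully substituted dialkyl peroxide and the silyl ether should not react at this temperature.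

Step 9
Reactants: 12 7-[(3S,5S)-5-[2-(tert-butyldiphenylsilyloxy)ethyl]-3,5-dimethyl-1,2-dioxolan-3-yl]heptanal
Product: 13 (2E)-9-[(3S,5S)-5-[2-(tert-butyldiphenylsilyloxy)ethyl]-3,5-dimethyl-1,2-dioxolan-3-yl]non-2-enal
Conditions: Ph3P=CHCHO (1.3 equiv), toluene, 80 °C
Reagents that add atoms: (triphenylphosphoranylidene)acetaldehyde, O=CC=P(c1ccccc1)(c1ccccc1)c1ccccc1
Why: Wittig reaction of a stabilised ylide, which gives the E-enal (C7=C8) under thermodynamic control. The enal is much less electrophilic than 12, so a second homologation should be slow, and the ylide has no free phosphine lone pair to reduce the O–O bond.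

Step 10
Reactants: 14 (Z)-hex-3-en-1-ol
Product: 15 5-[(Z)-hex-3-enylsulfanyl]-1-phenyl-1H-tetrazole
Conditions: 1-phenyl-1H-tetrazole-5-thiol, PPh3, DIAD, THF, 0 °C → rt
Reagents that add atoms: 1-phenyl-1H-tetrazole-5-thiol, Sc1nnnn1-c1ccccc1
Why: Mitsunobu thioetherification: the primary alcohol is activated as an alkoxyphosphonium ion and displaced by the acidic thiol in an SN2 step that does not touch the Z-alkene.

Step 11
Reactants: 15 5-[(Z)-hex-3-enylsulfanyl]-1-phenyl-1H-tetrazole; 5 hydrogen peroxide
Product: 16 5-[(Z)-hex-3-enylsulfonyl]-1-phenyl-1H-tetrazole
Conditions: 5 (30% aq.), (NH4)6Mo7O24·4H2O (cat.), EtOH, 0 °C → rt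
Reagents that add atoms: none
Why: Molybdate-catalysed peroxo oxidation of sulfide to sulfone; sulfur is oxidised far faster than an isolated 1,2-disubstituted alkene is epoxidised, so the Z-alkene should survive.

Step 12
Reactants: 13 (2E)-9-[(3S,5S)-5-[2-(tert-butyldiphenylsilyloxy)ethyl]-3,5-dimethyl-1,2-dioxolan-3-yl]non-2-enal; 16 5-[(Z)-hex-3-enylsulfonyl]-1-phenyl-1H-tetrazole
Product: 17 tert-butyl-[2-[(3S,5S)-3,5-dimethyl-5-[(7E,9E,12Z)-pentadeca-7,9,12-trienyl]-1,2-dioxolan-3-yl]ethoxy]diphenylsilane
Conditions: 16 (1.3 equiv), KN(SiMe3)2 (1.25 equiv), DME, −60 °C; then 13, −60 °C → rt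
Reagents that add atoms: none
Why: Julia–Kocienski olefination: the potassium sulfonyl carbanion adds to the aldehyde, the alkoxide undergoes Smiles transfer of the phenyltetrazole, and loss of SO2 and tetrazololate forms C9=C10, for which the potassium counter-ion in DME favours the anti adduct and hence E. C7=C8 and C12=C13 are carried in unchanged, and the ring, having no hydrogen on C3 or C5 and no carbonyl β to the peroxide at this stage, should tolerate the amide base.

Step 13
Reactants: 17 tert-butyl-[2-[(3S,5S)-3,5-dimethyl-5-[(7E,9E,12Z)-pentadeca-7,9,12-trienyl]-1,2-dioxolan-3-yl]ethoxy]diphenylsilane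
Product: 18 2-[(3S,5S)-3,5-dimethyl-5-[(7E,9E,12Z)-pentadeca-7,9,12-trienyl]-1,2-dioxolan-3-yl]ethanol
Conditions: Bu4NF, THF, 0 °C → rt
Reagents that add atoms: none
Why: Fluoride-induced desilylation driven by the Si–F bond; neither the peroxide nor the triene reacts with fluoride under these conditions.

Step 14
Reactants: 18 2-[(3S,5S)-3,5-dimethyl-5-[(7E,9E,12Z)-pentadeca-7,9,12-trienyl]-1,2-dioxolan-3-yl]ethanol
Product: 20 2-[(3R,5S)-3,5-dimethyl-5-[(7E,9E,12Z)-pentadeca-7,9,12-trienyl]-1,2-dioxolan-3-yl]acetic acid, via dioxolanylacetaldehyde 19 (not isolated)
Conditions: Dess–Martin periodinane, NaHCO3, CH2Cl2, 0 °C; filter, concentrate cold; then NaClO2, NaH2PO4, 2-methylbut-2-ene (large excess), t-BuOH/H2O, 0 °C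
Reagents that add atoms: sodium chlorite, [Na+].[O-]Cl=O
Why: Dess–Martin oxidation gives the β-peroxy aldehyde under buffered, non-basic conditions, and Pinnick oxidation converts it at once to the acid while 2-methylbut-2-ene intercepts hypochlorous acid before it can attack the diene. No stereocentre is touched; the descriptor at C3 changes from S to R only through the sequence rule.

## Compound list

1 | monomethyl suberate (8-methoxy-8-oxooctanoic acid) | COC(=O)CCCCCCC(=O)O | starting material
2 | methyl 8-chloro-8-oxooctanoate | COC(=O)CCCCCCC(=O)Cl | intermediate
3 | methyl 8-oxononanoate | COC(=O)CCCCCCC(C)=O | intermediate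
4 | methyl 8,8-dimethoxynonanoate | COC(=O)CCCCCCC(C)(OC)OC | intermediate
5 | hydrogen peroxide | OO | starting material
6 | methyl 8-hydroperoxy-8-methoxynonanoate (racemic) | COC(=O)CCCCCCC(C)(OC)OO | intermediate
7 | methyl 8-methoxy-8-(triethylsilylperoxy)nonanoate (racemic) | COC(C)(CCCCCCC(=O)OC)OO[Si](CC)(CC)CC | intermediate
8 | 3-methylbut-3-en-1-ol | C=C(C)CCO | starting material
9 | tert-butyl(3-methylbut-3-enyloxy)diphenylsilane | C=C(C)CCO[Si](c1ccccc1)(c1ccccc1)C(C)(C)C | intermediate
10 | methyl 7-[(3S*,5S*)-5-[2-(tert-butyldiphenylsilyloxy)ethyl]-3,5-dimethyl-1,2-dioxolan-3-yl]heptanoate (trans racemate; one enantiomer drawn) | COC(=O)CCCCCC[C@@]1(C)C[C@](C)(CCO[Si](c2ccccc2)(c2ccccc2)C(C)(C)C)OO1 | intermediate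
11 | methyl 7-[(3S,5S)-5-[2-(tert-butyldiphenylsilyloxy)ethyl]-3,5-dimethyl-1,2-dioxolan-3-yl]heptanoate (single enantiomer) | COC(=O)CCCCCC[C@@]1(C)C[C@](C)(CCO[Si](c2ccccc2)(c2ccccc2)C(C)(C)C)OO1 | intermediate
12 | 7-[(3S,5S)-5-[2-(tert-butyldiphenylsilyloxy)ethyl]-3,5-dimethyl-1,2-dioxolan-3-yl]heptanal | O=CCCCCCC[C@@]1(C)C[C@](C)(CCO[Si](c2ccccc2)(c2ccccc2)C(C)(C)C)OO1 | intermediate
13 | (2E)-9-[(3S,5S)-5-[2-(tert-butyldiphenylsilyloxy)ethyl]-3,5-dimethyl-1,2-dioxolan-3-yl]non-2-enal | O=C/C=C/CCCCCC[C@@]1(C)C[C@](C)(CCO[Si](c2ccccc2)(c2ccccc2)C(C)(C)C)OO1 | intermediate
14 | (Z)-hex-3-en-1-ol | CC/C=C\CCO | starting material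
15 | 5-[(Z)-hex-3-enylsulfanyl]-1-phenyl-1H-tetrazole | CC/C=C\CCSc1nnnn1-c1ccccc1 | intermediate
16 | 5-[(Z)-hex-3-enylsulfonyl]-1-phenyl-1H-tetrazole | CC/C=C\CCS(=O)(=O)c1nnnn1-c1ccccc1 | intermediate
17 | tert-butyl-[2-[(3S,5S)-3,5-dimethyl-5-[(7E,9E,12Z)-pentadeca-7,9,12-trienyl]-1,2-dioxolan-3-yl]ethoxy]diphenylsilane | CC/C=C\C/C=C/C=C/CCCCCC[C@@]1(C)C[C@](C)(CCO[Si](c2ccccc2)(c2ccccc2)C(C)(C)C)OO1 | intermediate
18 | 2-[(3S,5S)-3,5-dimethyl-5-[(7E,9E,12Z)-pentadeca-7,9,12-trienyl]-1,2-dioxolan-3-yl]ethanol | CC/C=C\C/C=C/C=C/CCCCCC[C@@]1(C)C[C@](C)(CCO)OO1 | intermediate
19 | 2-[(3R,5S)-3,5-dimethyl-5-[(7E,9E,12Z)-pentadeca-7,9,12-trienyl]-1,2-dioxolan-3-yl]acetaldehyde | CC/C=C\C/C=C/C=C/CCCCCC[C@@]1(C)C[C@](C)(CC=O)OO1 | intermediate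
20 | 2-[(3R,5S)-3,5-dimethyl-5-[(7E,9E,12Z)-pentadeca-7,9,12-trienyl]-1,2-dioxolan-3-yl]acetic acid | CC/C=C\C/C=C/C=C/CCCCCC[C@@]1(C)C[C@](C)(CC(=O)O)OO1 | target

## Step count and least certain steps

Total step count: 14. Longest linear sequence: 11 steps (1, 2, 3, 4, 6, 7, 8, 9, 12, 13, 14).

Perhydrolysis (step 3). The likely failure is over-exchange: the mono-peroxyketal can ionise again under the acid and take up a second H2O2, or adventitious water can return the ketone, because all these species equilibrate through the same oxocarbenium ion. The fallback sets out from 3 and returns at 6. Wittig methylenation of 3 (Ph3P=CH2 from Ph3PCH3Br and KOt-Bu, THF, 0 °C) gives methyl 8-methylnon-8-enoate F1. Ozonolysis of F1 in CH2Cl2/MeOH at −78 °C should cleave the primary ozonide mainly to formaldehyde and the more substituted carbonyl oxide, which methanol traps to give 6 directly, with no acid-mediated equilibrium.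

Annulation (step 6, the key step). Two processes are most likely to hurt. The first is unselective ring closure giving cis and trans in similar amounts. The second is premature collapse of the cationic intermediates, by proton loss from the C3 cation or Hock-type migration in the peroxycarbenium ion; this is favoured because the silyloxyethyl group lowers the nucleophilicity of 9 inductively. The fallback exchanges the roles of the fragments; it sets out from 9 and 3 and returns at 10. Ozonolysis of 9 in CH2Cl2/MeOH at −78 °C gives tert-butyl(3-hydroperoxy-3-methoxybutoxy)diphenylsilane F2. Silylation (Et3SiCl, imidazole) gives tert-butyl[3-methoxy-3-(triethylsilylperoxy)butoxy]diphenylsilane F3. F3 is then ionised with SnCl4 in CH2Cl2 at −78 °C in the presence of the unfunctionalised and more nucleophilic methyl 8-methylnon-8-enoate F1 (made from 3 as above). This is the same known annulation, but it forms C3–C4 and O1–C5, and it leads to the same compound 10. The relative configuration would still have to be sorted by chromatography.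

Resolution (step 7). The likely failure is insufficient discrimination of the enantiomers on the stationary phase, because the stereocentres are flanked only by flexible alkyl groups and the molecule is very lipophilic. The fallback is a classical resolution through covalent diastereomers; it sets out from 10 and returns at 11. Desilylation of 10 (Bu4NF, THF) gives methyl 7-[(3S*,5S*)-5-(2-hydroxyethyl)-3,5-dimethyl-1,2-dioxolan-3-yl]heptanoate F4. Acylation with (1S)-camphanic chloride (Et3N, DMAP, CH2Cl2) gives two diastereomeric esters, to be separated by chromatography or crystallisation. The wanted one is 2-[(3S,5S)-5-(7-methoxy-7-oxoheptyl)-3,5-dimethyl-1,2-dioxolan-3-yl]ethyl (1S,4R)-4,7,7-trimethyl-3-oxo-2-oxabicyclo[2.2.1]heptane-1-carboxylate F5. Methanolysis (K2CO3, MeOH) releases methyl 7-[(3S,5S)-5-(2-hydroxyethyl)-3,5-dimethyl-1,2-dioxolan-3-yl]heptanoate F6. Resilylation (t-BuPh2SiCl, imidazole) gives 11.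

Partial reduction (step 8). The likely failure is collapse of the aluminium hemiacetal before the quench, so that reduction runs on to the alcohol while some ester remains. The fallback sets out from 11 and returns at 12. Complete reduction with excess i-Bu2AlH (−78 → 0 °C) gives 7-[(3S,5S)-5-[2-(tert-butyldiphenylsilyloxy)ethyl]-3,5-dimethyl-1,2-dioxolan-3-yl]heptan-1-ol F7. Dess–Martin oxidation (NaHCO3, CH2Cl2) then gives 12.

Olefination (step 12). The likely failure is erosion of E-selectivity at C9=C10: conjugated aldehydes discriminate less between syn and anti adducts, and the adducts can partly revert. Deprotonation of the enal at its γ-position is a second risk. The fallback replaces kinetic by thermodynamic control; it sets out from 17 as obtained (mixture of C9=C10 isomers) and returns at 17. Catalytic I2 in hexane under ambient light should equilibrate the conjugated diene to the E,E isomer through reversible iodine-atom addition. The isolated 12Z alkene gives no stabilised radical on such addition and should isomerise much more slowly. No new compound is made.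

Final oxidation (step 14). The likely failures are β-elimination of the peroxide oxygen from aldehyde 19 while it waits between the two stages, and electrophilic chlorination of the diene by hypochlorite that escapes the scavenger. The fallback is a one-stage nitroxyl oxidation; it sets out from 18 and returns at 20. TEMPO (cat.) and PhI(OAc)2 in MeCN/aqueous pH 7 phosphate buffer at 0 °C oxidise the alcohol to the acid; 19 is hydrated and oxidised further as fast as it forms, and no chlorine oxidant is present. No new compound is made.

## Further compounds

F1 | step 3 | methyl 8-methylnon-8-enoate | C=C(C)CCCCCCC(=O)OC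
F2 | step 6 | tert-butyl(3-hydroperoxy-3-methoxybutoxy)diphenylsilane (racemic) | COC(C)(CCO[Si](c1ccccc1)(c1ccccc1)C(C)(C)C)OO
F3 | step 6 | tert-butyl[3-methoxy-3-(triethylsilylperoxy)butoxy]diphenylsilane (racemic) | COC(C)(CCO[Si](c1ccccc1)(c1ccccc1)C(C)(C)C)OO[Si](CC)(CC)CC
F4 | step 7 | methyl 7-[(3S*,5S*)-5-(2-hydroxyethyl)-3,5-dimethyl-1,2-dioxolan-3-yl]heptanoate (trans racemate; one enantiomer drawn) | COC(=O)CCCCCC[C@@]1(C)C[C@](C)(CCO)OO1
F5 | step 7 | 2-[(3S,5S)-5-(7-methoxy-7-oxoheptyl)-3,5-dimethyl-1,2-dioxolan-3-yl]ethyl (1S,4R)-4,7,7-trimethyl-3-oxo-2-oxabicyclo[2.2.1]heptane-1-carboxylate | COC(=O)CCCCCC[C@@]1(C)C[C@](C)(CCOC(=O)[C@@]23CC[C@@](C)(C(=O)O2)C3(C)C)OO1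
F6 | step 7 | methyl 7-[(3S,5S)-5-(2-hydroxyethyl)-3,5-dimethyl-1,2-dioxolan-3-yl]heptanoate (single enantiomer) | COC(=O)CCCCCC[C@@]1(C)C[C@](C)(CCO)OO1
F7 | step 8 | 7-[(3S,5S)-5-[2-(tert-butyldiphenylsilyloxy)ethyl]-3,5-dimethyl-1,2-dioxolan-3-yl]heptan-1-ol | OCCCCCCC[C@@]1(C)C[C@](C)(CCO[Si](c2ccccc2)(c2ccccc2)C(C)(C)C)OO1
F0 | step 12 | none | none
F0 | step 14 | none | none
A1 | alternative 1 | 3,5-dimethoxy-3,5-dimethyl-1,2-dioxolane (stereoisomer mixture) | COC1(C)CC(C)(OC)OO1
A2 | alternative 1 | 1-methoxy-1-(trimethylsilyloxy)ethene | C=C(OC)O[Si](C)(C)C
A3 | alternative 1 | dimethyl 2,2'-[(3R,5R)-3,5-dimethyl-1,2-dioxolane-3,5-diyl]diacetate (formed as the racemate) | COC(=O)C[C@@]1(C)C[C@](C)(CC(=O)OC)OO1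
A4 | alternative 2 | (3R,5E)-12-(tert-butyldiphenylsilyloxy)-3-hydroperoxy-3,5-dimethyldodec-5-en-1-ol | CC(C)(C)[Si](c1ccccc1)(c1ccccc1)OCCCCCC/C=C(\C)C[C@](C)(CCO)OO
A5 | alternative 2 | 2-[(3S,5R)-5-[(1S)-7-(tert-butyldiphenylsilyloxy)-1-iodoheptyl]-3,5-dimethyl-1,2-dioxolan-3-yl]ethanol | CC(C)(C)[Si](c1ccccc1)(c1ccccc1)OCCCCCC[C@H](I)[C@@]1(C)C[C@](C)(CCO)OO1
A6 | alternative 3 | bis[(2R)-2-methyloxetan-2-yl]methane | C[C@@]1(CCO1)C[C@@]2(C)CCO2
A7 | alternative 3 | 2,2'-[(3S,5S)-3,5-dimethyl-1,2-dioxolane-3,5-diyl]diethanol | OCC[C@@]1(C)C[C@](C)(CCO)OO1
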